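## Retrosynthetic overview

1. Target numbering (used for all intermediates): bicyclo[3.3.1]nonan-9-one with C-1 carbinol bridgehead, C-2 CH2, C-3 CHN, C-4 CHOH, C-5 CH bridgehead, C-6 CHOMe, C-7/C-8 oxirane, C-9 ketone. Ring A = C-1, C-2, C-3, C-4, C-5, C-9; ring B = C-1, C-9, C-5, C-6, C-7, C-8.
2. Enabling feature: C-5 is the shared α-carbon of a β-hydroxy ketone (C-4–OH/C-9=O, ring A) and a β-methoxy ketone (C-6–OMe/C-9=O, ring B), and the C-2 methylene sits axial on ring B at C-1. Cutting C-4–C-5 (aldol) together with C-6–OMe (oxa-Michael) opens ring A to a monocyclic 4,5-epoxycyclohex-2-enone with an α-amido aldehyde tether, stored as a spiro-lactol through the C-1 oxygen (temporary ring).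
3. C-1 to C-9 with N at C-3 are the carbons of L-o-tyrosine. The C-1–O bond and the C-9 ketone come from a dearomatizing ortho-spirolactonization of the N-acylated amino acid (temporary γ-lactone, sets C-1); the oxirane then goes onto the distal C-7=C-8 bond.
4. Order of ring formation: ring B (arene to dienone, step 3), oxirane (step 4), ring A (step 7, last). The lactone/lactol ring is temporary and is opened in step 7.
5. The (E)-dodec-2-enoyl amide is installed first, so no nitrogen protecting group is needed.

Key step: step 7

Assumption: L-o-tyrosine, (2S)-2-amino-3-(2-hydroxyphenyl)propanoic acid, is taken as purchasable in enantiopure form.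

## Route

Step 1
Reactants: 1 (2E)-dodec-2-enoic acid; 2 N-hydroxysuccinimide
Product: 3 2,5-dioxopyrrolidin-1-yl (2E)-dodec-2-enoate
Conditions: DCC (1.05 equiv), EtOAc, 0 °C to rt; filter
Reagents that add atoms: none
Why: Steglich-type carbodiimide esterification should give the isolable active ester without touching the E-alkene.

Step 2
Reactants: 3 2,5-dioxopyrrolidin-1-yl (2E)-dodec-2-enoate; 4 L-o-tyrosine
Product: 5 (2S)-2-[(2E)-dodec-2-enamido]-3-(2-hydroxyphenyl)propanoic acid
Conditions: NaHCO3 (2.2 equiv), THF/H2O 1:1, 0 °C to rt; then 1 M HCl to pH 2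
Reagents that add atoms: none
Why: Aminolysis of the active ester (Schotten–Baumann-type conditions) should acylate only the amine at pH 8, the phenol staying free, and the C-3 centre is not at risk because the amino acid carboxyl is never activated.

Step 3
Reactants: 5 (2S)-2-[(2E)-dodec-2-enamido]-3-(2-hydroxyphenyl)propanoic acid
Product: 6 (3S,5S)-3-[(2E)-dodec-2-enamido]-1-oxaspiro[4.5]deca-7,9-diene-2,6-dione
Conditions: C2-symmetric 2-iodo-1,3-bis[1-(mesitylcarbamoyl)ethoxy]benzene (10 mol %, the antipode that delivers (3S,5S)-6), mCPBA (1.3 equiv), CH2Cl2/(CF3)2CHOH 4:1, −20 °C; crude 6 taken on at once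
Reagents that add atoms: none
Why: Kita-type oxidative dearomatizing spirolactonization: the aryl-λ3-iodane made in situ activates the phenol oxygen and the tethered carboxylate closes 5-exo on the alkyl-bearing ortho carbon (C-1), so the tether fixes ortho over para attack, and the spiro centre should be set by the chiral iodane (antipode to be confirmed as the matched one) helped by the C-3 amide turning away from the iodane-bearing C-9 oxygen, the spiro epimer being a separable diastereomer.

Step 4
Reactants: 6 (3S,5S)-3-[(2E)-dodec-2-enamido]-1-oxaspiro[4.5]deca-7,9-diene-2,6-dione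
Product: 7 (3S,5S,9S,10S)-9,10-epoxy-3-[(2E)-dodec-2-enamido]-1-oxaspiro[4.5]dec-7-ene-2,6-dione
Conditions: DMDO (1.2 equiv), acetone, −20 to 0 °C
Reagents that add atoms: dimethyldioxirane (CC1(C)OO1)
Why: Dioxirane epoxidation is electrophilic and should pick the distal C-7=C-8 bond of the dienone over the two carbonyl-conjugated α,β bonds (C-5=C-6 and the side-chain unsaturated amide), approaching from the face of the small lactone oxygen because the other face carries the lactone methylene C-2 and the C-3 amide, which sets C-7 and C-8 syn to the C-1 oxygen.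

Step 5
Reactants: 7 (3S,5S,9S,10S)-9,10-epoxy-3-[(2E)-dodec-2-enamido]-1-oxaspiro[4.5]dec-7-ene-2,6-dione
Product: 8 9,10-epoxy-3-[(2E)-dodec-2-enamido]-1-oxaspiro[4.5]dec-7-ene-2,6-diol (lactol and allylic alcohol; epimers at C-4 and C-9 of the target numbering, other centres as in 7)
Conditions: iBu2AlH (3.5 equiv), CH2Cl2, −78 °C; aq. potassium sodium tartrate (KNaC4H4O6)
Reagents that add atoms: none
Why: iBu2AlH at −78 °C should reduce the lactone only to the aluminium hemiacetal (lactol after work-up) and the enone carbonyl in the 1,2 sense while the N-aluminated amide and the oxirane survive; the two new carbinol centres are unselective but temporary, C-9 being re-oxidized in step 6 and C-4 being set in step 7.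

Step 6
Reactants: 8 9,10-epoxy-3-[(2E)-dodec-2-enamido]-1-oxaspiro[4.5]dec-7-ene-2,6-diol
Product: 9 (3S,5S,9S,10S)-9,10-epoxy-2-hydroxy-3-[(2E)-dodec-2-enamido]-1-oxaspiro[4.5]dec-7-en-6-one (both lactol anomers)
Conditions: activated MnO2 (15 equiv), CH2Cl2, rt
Reagents that add atoms: none
Why: MnO2 oxidizes allylic alcohols selectively, so the C-9 carbinol should return to the enone while the saturated lactol (lactol isomers equilibrate through the open aldehyde, none being an allylic alcohol), the oxirane and the amide are left, giving the aldehyde oxidation level at C-4 beside an intact enone.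

Step 7
Reactants: 9 (3S,5S,9S,10S)-9,10-epoxy-2-hydroxy-3-[(2E)-dodec-2-enamido]-1-oxaspiro[4.5]dec-7-en-6-one
Product: 12 N-[(1S,3S,4R,5S,6S,7S,8S)-7,8-epoxy-1,4-dihydroxy-6-methoxy-9-oxobicyclo[3.3.1]nonan-3-yl]-(2E)-dodec-2-enamide (CNP0137540.1), via open hydroxy aldehyde 10 (not isolated), via sodium enolate 11 (not isolated)
Conditions: NaOMe (0.2 equiv), MeOH, −20 to 0 °C; aq. NH4Cl
Reagents that add atoms: methanol (CO)
Why: Catalytic methoxide opens the lactol to the hydroxy aldehyde 10, adds reversibly to C-6 of the enone (oxa-Michael) to give the C-9/C-5 enolate 11, and this enolate adds to the tethered aldehyde (C-5–C-4 bond), which closes ring A; the closest known reaction type is the alkoxide-triggered oxa-Michael/intramolecular aldol cascade of quinol-derived cyclohexenones that carry an amido aldehyde side chain. Ring A closes in the 6-(enolendo)-exo-trig mode through a chair in which the C-2 methylene, axial on ring B at C-1, delivers the aldehyde to one face of C-5 only, so C-5 is controlled by C-1. C-6 is controlled by the same event: only the adduct with methoxide trans to the incoming C-4 (antiparallel addition, trans-diaxial across C-5/C-6, hence syn to the oxirane) has an enolate that can reach the aldehyde, and the cis adduct should return by retro-Michael. C-4 should be set by a sodium-bridged closed (Zimmerman–Traxler-like) transition state that holds the aldehyde oxygen gauche to C-9, giving the axial hydroxyl cis to the amide and hydrogen-bonded to the C-9 carbonyl, while C-3 is carried from the amino acid with its amide equatorial (a C-3 epimer formed by aldehyde enolization could cyclize only with an endo amide and should drain back). The step needs conjugate addition at C-6 to beat attack on the vinyl oxirane and C-enolization of the aldehyde, which the large excess of methanol, the catalytic base and the low temperature should secure. The product should be a sink because C-5 is then a bridgehead, so loss of methoxide by enolization toward C-5 is forbidden by Bredt's rule.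

## Compound list

1 | (2E)-dodec-2-enoic acid | CCCCCCCCC/C=C/C(=O)O | starting material
2 | N-hydroxysuccinimide | ON1C(=O)CCC1=O | starting material
3 | 2,5-dioxopyrrolidin-1-yl (2E)-dodec-2-enoate | CCCCCCCCC/C=C/C(=O)ON1C(=O)CCC1=O | intermediate
4 | L-o-tyrosine, (2S)-2-amino-3-(2-hydroxyphenyl)propanoic acid | N[C@@H](Cc1ccccc1O)C(=O)O | starting material
5 | (2S)-2-[(2E)-dodec-2-enamido]-3-(2-hydroxyphenyl)propanoic acid | CCCCCCCCC/C=C/C(=O)N[C@@H](Cc1ccccc1O)C(=O)O | intermediate
6 | (3S,5S)-3-[(2E)-dodec-2-enamido]-1-oxaspiro[4.5]deca-7,9-diene-2,6-dione | CCCCCCCCC/C=C/C(=O)N[C@H]1C[C@@]2(OC1=O)C(=O)C=CC=C2 | intermediate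
7 | (3S,5S,9S,10S)-9,10-epoxy-3-[(2E)-dodec-2-enamido]-1-oxaspiro[4.5]dec-7-ene-2,6-dione, oxirane syn to the lactone oxygen | CCCCCCCCC/C=C/C(=O)N[C@H]1C[C@@]2(OC1=O)C(=O)C=C[C@@H]1O[C@@H]12 | intermediate
8 | 9,10-epoxy-3-[(2E)-dodec-2-enamido]-1-oxaspiro[4.5]dec-7-ene-2,6-diol, epimers at the lactol carbon and at the allylic carbinol, other centres as in 7 | CCCCCCCCC/C=C/C(=O)N[C@H]1C[C@@]2(OC1O)C(O)C=C[C@@H]1O[C@@H]12 | intermediate
9 | (3S,5S,9S,10S)-9,10-epoxy-2-hydroxy-3-[(2E)-dodec-2-enamido]-1-oxaspiro[4.5]dec-7-en-6-one, both lactol anomers | CCCCCCCCC/C=C/C(=O)N[C@H]1C[C@@]2(OC1O)C(=O)C=C[C@@H]1O[C@@H]12 | intermediate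
10 | open hydroxy aldehyde form of 9 (free C-1 hydroxyl, C-4 aldehyde, epoxy enone), formed in the flask | CCCCCCCCC/C=C/C(=O)N[C@H](C=O)C[C@@]1(O)C(=O)C=C[C@@H]2O[C@@H]21 | intermediate
11 | sodium C-9/C-5 enolate of the C-6 methoxide adduct of 10 (methoxy syn to the oxirane), formed in the flask | CCCCCCCCC/C=C/C(=O)N[C@H](C=O)C[C@@]1(O)C([O-])=C[C@H](OC)[C@@H]2O[C@@H]21.[Na+] | intermediate
12 | N-[(1S,3S,4R,5S,6S,7S,8S)-7,8-epoxy-1,4-dihydroxy-6-methoxy-9-oxobicyclo[3.3.1]nonan-3-yl]-(2E)-dodec-2-enamide, CNP0137540.1 | CCCCCCCCC/C=C/C(=O)N[C@H]1C[C@@]2(O)C(=O)[C@@H]([C@H]1O)[C@H](OC)[C@@H]1O[C@@H]12 | target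

## Step count and risks

Total step count: 7. Longest linear sequence: 7 steps (from acid 1; 6 from L-o-tyrosine 4).

The three steps most likely to fail:

Step 7. What may go wrong: base-induced opening or isomerization of the γ,δ-epoxy enone, or C-attack of the aldehyde enolate on C-6, may outrun the conjugate addition of methoxide, so that the cascade does not reach the aldol. The fallback moves the oxirane behind the closure of ring A, with the order of the two carbocycles unchanged; it sets out from 6 and comes back at 12. Dienone 6 would be reduced with iBu2AlH (CH2Cl2, −78 °C) to the dienol lactol F1. MnO2 would return the ketone and give the dienone lactol F2. NaOMe in MeOH would run the same lactol-opening/oxa-Michael/aldol cascade on this oxirane-free substrate and give the bicyclic 7,8-alkene F3. VO(acac)2/tBuOOH (CH2Cl2, 0 °C), directed by the allylic tertiary hydroxyl at C-1 and by the convex face of the bicycle, would then install the oxirane and give 12.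

Step 3. What may go wrong: weak diastereocontrol at the spiro carbon (mismatched pairing of catalyst and side-chain stereocentre), or slow catalytic turnover that lets the dienone dimerize by [4+2] cycloaddition. The fallback replaces catalyst control by separation and recycling; it sets out from 5 and comes back at 6. Acid 5 would be oxidized with stoichiometric PhI(OAc)2 in (CF3)2CHOH at −20 °C, dilute and cold. The two spiro epimers are diastereomers and would be separated by chromatography into 6 and the (3S,5R)-spirolactone F4. F4 would be returned to 5 by reductive rearomatization with zinc dust in acetic acid (cleavage of the α-acyloxy ketone C–O bond) and oxidized again.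

Step 4. What may go wrong: reversed facial selectivity, the dioxirane attacking C-7=C-8 from the face of the lactone methylene (for instance through hydrogen bonding to the amide N–H). The fallback delivers the oxygen in two steps, anti to a first electrophile, which reverses the facial outcome; it sets out from 6 and comes back at 7. NBS in aqueous acetone would form the bromonium ion on the face that electrophiles prefer, and water would open it anti at the allylic carbon C-7 to give the trans-bromohydrin F5. K2CO3 in dry acetone would close the oxirane by intramolecular displacement of bromide with inversion at C-8, so that the oxygen ends on the face opposite to the first attack, giving 7.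

## Further compounds

F1 | step 7 | dienol lactol, 3-[(2E)-dodec-2-enamido]-1-oxaspiro[4.5]deca-7,9-diene-2,6-diol (epimers at both carbinol carbons) | CCCCCCCCC/C=C/C(=O)N[C@H]1C[C@@]2(OC1O)C(O)C=CC=C2
F2 | step 7 | dienone lactol, 2-hydroxy-3-[(2E)-dodec-2-enamido]-1-oxaspiro[4.5]deca-7,9-dien-6-one (both anomers) | CCCCCCCCC/C=C/C(=O)N[C@H]1C[C@@]2(OC1O)C(=O)C=CC=C2
F3 | step 7 | bicyclic 7,8-alkene, N-[(1S,3S,4R,5S,6R)-1,4-dihydroxy-6-methoxy-9-oxobicyclo[3.3.1]non-7-en-3-yl]-(2E)-dodec-2-enamide | CCCCCCCCC/C=C/C(=O)N[C@H]1C[C@@]2(O)C(=O)[C@@H]([C@H]1O)[C@H](OC)C=C2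
F4 | step 3 | (3S,5R)-3-[(2E)-dodec-2-enamido]-1-oxaspiro[4.5]deca-7,9-diene-2,6-dione | CCCCCCCCC/C=C/C(=O)N[C@H]1C[C@]2(OC1=O)C(=O)C=CC=C2
F5 | step 4 | trans-bromohydrin of 6, 10-bromo-9-hydroxy-3-[(2E)-dodec-2-enamido]-1-oxaspiro[4.5]dec-7-ene-2,6-dione (hydroxyl on the face of the lactone oxygen, bromine on the other face) | CCCCCCCCC/C=C/C(=O)N[C@H]1C[C@@]2(OC1=O)C(=O)C=C[C@H](O)[C@H]2Br
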